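The readings stem from a simulated flask from invented constants; the scatter is artificial.

Start with the easy step: the flask differs from the elm run by one charge, c(incoming ligand) of 0.0725 M against 0.049 M, while c(starting complex) is the same. The ligand is charged at 2.50 times the complex, so I freeze it at its charge, a rough pseudo-first-order view.

common to all: starting complex 0.029 M
- elm: incoming ligand 0.049 M; run made earlier
- ash: incoming ligand 0.11 M; run made earlier
- flask: incoming ligand 0.0725 M; time 3.0 min

- elm (time / min: complex with one exchanged / %): 0.333: 9.7; 0.500: 13.2; 1.00: 16.7; 1.50: 18.8; 3.00: 18.0
- ash (time / min: complex with one exchanged / %): 0.333: 18.3; 0.500: 22.6; 1.00: 21.7; 1.50: 19.6; 3.00: 12.1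

(readings scatter by 1 percentage point)

- the numbers in the tables scatter with a standard deviation of 1 percentage point

- when, up to 3.0 min, the flask holds most complex with one exchanged
- the amount of complex with one exchanged, in percent of the starting complex charged, at that time

Elm reads 18.8 % at 1.50 min and 18.0 % at 3.00 min; ash reads 22.6 % at 0.500 min and 21.7 % at 1.00 min. With a scatter of 1 point, I take each top to lie inside its pair, and elm, with less ligand, ends its rise later. Multiply each time by c(incoming ligand) and you have the peak dose, the charged ligand concentration times the time of the top. Elm allows 4.41 M·s to 8.82 M·s, ash 3.30 M·s to 6.60 M·s, so the common window runs from 4.41 M·s to 6.60 M·s. For the flask that means 1.01 min to 1.52 min, with a height between the two runs.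

The forecast says 1.2 min (0.9 min to 1.6 min) and 20.5 % (19 % to 22.5 %), since “both runs fall roughly on one curve”.

The flask gives 20.9 % at 1.20 min, inside both ranges, and its dose of 5.22 M·s lies in the window.

    complex with one exchanged ⇌ isomer of the product (K = 2.50, k = 0.0140 /s)
    complex with two exchanged + incoming ligand → leaving ligand + complex with three exchanged (k = 0.274 /M/s)
    starting complex + incoming ligand → leaving ligand + complex with one exchanged (k = 0.133 /M/s)
    complex with one exchanged + incoming ligand → leaving ligand + complex with two exchanged (k = 0.158 /M/s)

At 0.850 min the flask makes complex with one exchanged 1.20 times faster than it uses it up, each step taken net. The forward isomerisation alone, which takes no ligand, gives that complex a half-life of 0.83 min, shorter than the 1.5 min of starting complex by its ligand step, yet the window came from runs on either side of the flask and it held.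

Read the same flask at 5.0 min: even with the ligand frozen at the 41 % of its charge left then, the dose is 8.92 M·s, above the window, which puts that reading past the top. The computed flask holds 14.2 % then, less than the 20.9 % reached before.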